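**Retrosynthetic overview**

1. Feature used: in tetralin numbering (C1 isopropyl, C4 methyl, C5 and C6 hydroxyls, C7 formyl, C8 pyranone; ring A benzene, ring B carbocycle) the C6 oxygen and the C7 formyl carbon are ortho neighbours, so one silicon atom can tie them as O–Si–CH2. Diisopropylsilicon is chosen over dimethylsilicon so that the silyl ether survives chromatography and the coupling.
2. Target ⇒ aldehyde 24 (BBr3 removes three methyl ethers) ⇒ diol 23 (MnO2) ⇒ oxasilole 22 (Tamao oxidation cuts C7–Si and O–Si).
3. Ring A ⇒ fused 3-silyloxy-2-pyranone 20 with the tethered alkyne: intramolecular Diels–Alder across pyranone C3 and C6 forms C6–C7 and C8–C8a, then CO2 is lost.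
4. 20 ⇒ propargylsilyl ether 15 + 3-iodo styrylpyranone 19 (Sonogashira). 15 comes from hydroxypyranone 10, made from the silyl enol ether of (+)-menthone and benzyloxymalonyl dichloride; 19 comes from 4-methoxy-6-methyl-2-pyranone and 4-methoxybenzaldehyde.
5. Ring order: ring B with both stereocentres is bought as (+)-menthone, the 2-pyranone is fused on (step 4), and ring A is formed last (step 12); the styrylpyranone ring is made separately.

Key step: step 12

Assumption: the target structure gives no descriptor for the hindered C8–C3' biaryl axis, so the axis is left uncontrolled; (+)-menthone is taken as the commercial (2R,5S) enantiomer.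

**Route**

Step 1
Reactants: 1 (2R,5S)-(+)-menthone
Product: 3 trimethyl{[(3S,6R)-3-methyl-6-(propan-2-yl)cyclohex-1-en-1-yl]oxy}silane, via lithium enolate 2 (not isolated)
Conditions: LiN(iPr)2 (LDA, slight excess), THF, −78 °C; then TMSCl, −78 °C → rt
Reagents that add atoms: chlorotrimethylsilane, C[Si](C)(C)Cl; lithium diisopropylamide, CC(C)N([Li])C(C)C (lithium of 2 only)
Why: Kinetic enolate formation with the hindered amide should remove a proton from the open CH2 group and not from the isopropyl-bearing CH, so silyl trapping gives the less substituted enol ether and the isopropyl-bearing centre is never enolised.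

Step 2
Reactants: 4 dimethyl 2-(benzyloxy)malonate
Product: 5 2-(benzyloxy)malonic acid
Conditions: NaOH, H2O/MeOH, rt; then HCl (aq), 0 °C
Reagents that add atoms: sodium hydroxide, [Na+].[OH-]
Why: Saponification of both methyl esters should give the diacid, which is kept cold to avoid decarboxylation.

Step 3
Reactants: 5 2-(benzyloxy)malonic acid
Product: 6 2-(benzyloxy)malonyl dichloride
Conditions: (COCl)2, DMF (cat.), CH2Cl2, 0 °C → rt; used crude
Reagents that add atoms: oxalyl chloride, O=C(Cl)C(=O)Cl
Why: DMF-catalysed acid chloride formation should convert both carboxyl groups under conditions that leave the benzyl ether untouched.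

Step 4
Reactants: 3 menthone trimethylsilyl enol ether; 6 2-(benzyloxy)malonyl dichloride
Product: 8 (5S,8R)-3-(benzyloxy)-4-hydroxy-5-methyl-8-(propan-2-yl)-5,6,7,8-tetrahydro-2H-chromen-2-one, via keto acid chloride 7 (not isolated)
Conditions: Et2O, −78 °C → rt
Reagents that add atoms: none
Why: This is the known annulation of a silyl enol ether with a malonyl dichloride to a 4-hydroxy-2-pyranone: C-acylation at the enol ether carbon with loss of TMSCl gives 7, whose enol oxygen closes the lactone on the second acid chloride, after which the isopropyl-bearing centre sits on an enol lactone carbon and is no longer enolisable.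

Step 5
Reactants: 8 fused 3-benzyloxy-4-hydroxy-2-pyranone
Product: 9 (5S,8R)-3-(benzyloxy)-4-methoxy-5-methyl-8-(propan-2-yl)-5,6,7,8-tetrahydro-2H-chromen-2-one
Conditions: Me2SO4, K2CO3, acetone, reflux
Reagents that add atoms: dimethyl sulfate, COS(=O)(=O)OC
Why: O-Alkylation of 4-hydroxy-2-pyranones with dimethyl sulfate and carbonate is the standard route to 4-methoxy-2-pyranones and should favour this isomer over the 2-methoxy-4-pyranone.

Step 6
Reactants: 9 fused 3-benzyloxy-4-methoxy-2-pyranone
Product: 10 (5S,8R)-3-hydroxy-4-methoxy-5-methyl-8-(propan-2-yl)-5,6,7,8-tetrahydro-2H-chromen-2-one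
Conditions: H2 (1 atm), Pd/C, EtOAc, rt
Reagents that add atoms: none
Why: Hydrogenolysis of the benzyl ether should free the 3-hydroxyl, the tetrasubstituted pyranone double bonds being inert at 1 atm and room temperature.

Step 7
Reactants: 11 propargyl bromide; 12 dichlorodi(propan-2-yl)silane
Product: 14 chloro[di(propan-2-yl)](prop-2-yn-1-yl)silane, via allenylmagnesium bromide 13 (not isolated)
Conditions: Mg, HgCl2 (cat.), Et2O, 0 °C; then added to 12 (excess), Et2O, −78 °C → rt; distillation
Reagents that add atoms: magnesium, [Mg] (in 13 only)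
Why: Grignard formation gives the allenyl reagent, which silylates with allylic transposition (SE2') to the propargylsilane, and the hindered dichlorosilane should be substituted only once.

Step 8
Reactants: 10 fused 3-hydroxy-4-methoxy-2-pyranone; 14 chloro(diisopropyl)(propargyl)silane
Product: 15 (5S,8R)-3-{[di(propan-2-yl)(prop-2-yn-1-yl)silyl]oxy}-4-methoxy-5-methyl-8-(propan-2-yl)-5,6,7,8-tetrahydro-2H-chromen-2-one
Conditions: imidazole, DMF, 0 °C → rt
Reagents that add atoms: none
Why: O-Silylation of the acidic enolic hydroxyl with a chlorosilane and imidazole is routine, and the two isopropyl groups should make the silyl ether stable to chromatography.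

Step 9
Reactants: 16 4-methoxy-6-methyl-2H-pyran-2-one
Product: 17 3-iodo-4-methoxy-6-methyl-2H-pyran-2-one
Conditions: NIS, TFA (cat.), MeCN, rt, dark
Reagents that add atoms: N-iodosuccinimide, O=C1CCC(=O)N1I
Why: Electrophilic iodination should occur at C3, the nucleophilic carbon between the lactone carbonyl and the methoxy-bearing carbon, and is done before the electron-rich styrene is present.

Step 10
Reactants: 17 3-iodo-4-methoxy-6-methyl-2H-pyran-2-one; 18 4-methoxybenzaldehyde
Product: 19 3-iodo-4-methoxy-6-[(E)-2-(4-methoxyphenyl)ethenyl]-2H-pyran-2-one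
Conditions: Mg(OMe)2, MeOH, reflux; then dilute HCl
Reagents that add atoms: none
Why: Vinylogous aldol condensation at the 6-methyl group is the classical route to 6-styryl-4-methoxy-2-pyranones, and the E1cB dehydration should give the conjugated E-alkene under thermodynamic control.

Step 11
Reactants: 15 propargylsilyl ether; 19 3-iodo styrylpyranone
Product: 20 (5S,8R)-4-methoxy-3-{[(3-{4-methoxy-6-[(E)-2-(4-methoxyphenyl)ethenyl]-2-oxo-2H-pyran-3-yl}prop-2-yn-1-yl)di(propan-2-yl)silyl]oxy}-5-methyl-8-(propan-2-yl)-5,6,7,8-tetrahydro-2H-chromen-2-one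
Conditions: PdCl2(PPh3)2 (cat.), CuI (cat.), Et3N, THF, rt, degassed; chromatography on Et3N-deactivated silica
Reagents that add atoms: none
Why: Sonogashira coupling of the iodide with the terminal propargylsilane should proceed at room temperature, where the silyl ether survives and the neighbouring methoxy oxygen does not cyclise onto the new alkyne.

Step 12
Reactants: 20 tethered pyranone–alkyne
Product: 22 oxasilole-fused tetralin (C5 methoxy, C6–O–Si(iPr)2–CH2–C7 five-membered ring, C8 bearing the 4-methoxy-6-[(E)-4-methoxystyryl]-2-oxo-2H-pyran-3-yl group; 1R,4S in tetralin numbering), via bridged lactone 21 (not isolated)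
Conditions: PhMe (0.005 M), BHT (cat.), 150 °C, sealed tube
Reagents that add atoms: none
Why: Proposed new method: the 3-silyloxy-4-methoxy-2-pyranone is an electron-rich diene and the alkyne, held by the O–Si–CH2 tether, can reach pyranone C3 only with its CH2-bearing carbon and C6 only with its pyranone-bearing carbon, so a thermal intramolecular [4+2] cycloaddition should give the bridged lactone 21, which loses CO2 by retro-[4+2] and leaves the benzene ring with the new C6–C7 and C8–C8a bonds. The closest known reactions are the intermolecular Diels–Alder/CO2-loss sequence of 3-silyloxy-2-pyranones with alkynes and silicon-tethered intramolecular Diels–Alder reactions, which have not been combined on one substrate. Ring A closes by the [4+2] cycloaddition and is aromatised by the extrusion, and the five-membered 1,2-oxasilole closes in the same event in the fused (5-exo-dig-like) mode, the two isopropyl groups on silicon favouring the folded conformer (Thorpe–Ingold effect). No stereocentre is formed, because both bridgeheads of 21 become arene carbons, so the face of attack is irrelevant, and the two menthone-derived centres are not enolisable and see no base. The step needs regioselectivity, which the three-atom tether secures because the bridged mode is out of reach, and chemoselectivity for the tethered diene over the second pyranone and the styrene, which high dilution and the silyloxy donor on the reacting pyranone should secure. The C8–C3' axis is formed without control.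

Step 13
Reactants: 22 oxasilole-fused tetralin
Product: 23 3-[(5S,8R)-3-hydroxy-2-(hydroxymethyl)-4-methoxy-5-methyl-8-(propan-2-yl)-5,6,7,8-tetrahydronaphthalen-1-yl]-4-methoxy-6-[(E)-2-(4-methoxyphenyl)ethenyl]-2H-pyran-2-one
Conditions: H2O2 (30% aq), KF, KHCO3, THF/MeOH, rt → 40 °C; Na2S2O3 quench
Reagents that add atoms: hydrogen peroxide, OO
Why: In this Tamao oxidation, fluoride and hydroperoxide should add to the strained, aryloxy-substituted silicon, the benzylic carbon migrates from silicon to oxygen and hydrolysis frees the C6 phenol and the C7 hydroxymethyl group; it is run before the aldehyde exists so that no Dakin oxidation can occur.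

Step 14
Reactants: 23 hydroxymethyl phenol
Product: 24 (5S,8R)-3-hydroxy-4-methoxy-1-{4-methoxy-6-[(E)-2-(4-methoxyphenyl)ethenyl]-2-oxo-2H-pyran-3-yl}-5-methyl-8-(propan-2-yl)-5,6,7,8-tetrahydronaphthalene-2-carbaldehyde
Conditions: MnO2 (activated, excess), CH2Cl2, rt
Reagents that add atoms: none
Why: MnO2 oxidation of a benzylic (salicyl) alcohol should stop at the salicylaldehyde and leave the phenol, the styrene and the pyranones alone.

Step 15
Reactants: 24 trimethyl ether aldehyde
Product: 25 heimiomycin A, (5S,8R)-3,4-dihydroxy-1-{4-hydroxy-6-[(E)-2-(4-hydroxyphenyl)ethenyl]-2-oxo-2H-pyran-3-yl}-5-methyl-8-(propan-2-yl)-5,6,7,8-tetrahydronaphthalene-2-carbaldehyde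
Conditions: BBr3 (excess), CH2Cl2, −78 → 0 °C; then H2O
Reagents that add atoms: none
Why: BBr3 ether cleavage should remove the two aryl methyl ethers and the pyranone 4-methyl ether (a cleavage used on related styrylpyranones), the aldehyde returning on hydrolysis and the two benzylic stereocentres being untouched.

**Compound list**

1 | (2R,5S)-(+)-menthone | CC(C)[C@H]1CC[C@H](C)CC1=O | starting material
2 | lithium (3S,6R)-3-methyl-6-(propan-2-yl)cyclohex-1-en-1-olate | CC(C)[C@H]1CC[C@H](C)C=C1O[Li] | intermediate
3 | trimethyl{[(3S,6R)-3-methyl-6-(propan-2-yl)cyclohex-1-en-1-yl]oxy}silane | CC(C)[C@H]1CC[C@H](C)C=C1O[Si](C)(C)C | intermediate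
4 | dimethyl 2-(benzyloxy)malonate | COC(=O)C(OCc1ccccc1)C(=O)OC | starting material
5 | 2-(benzyloxy)malonic acid | OC(=O)C(OCc1ccccc1)C(=O)O | intermediate
6 | 2-(benzyloxy)malonyl dichloride | ClC(=O)C(OCc1ccccc1)C(Cl)=O | intermediate
7 | 2-(benzyloxy)-3-[(3R,6S)-6-methyl-2-oxo-3-(propan-2-yl)cyclohexyl]-3-oxopropanoyl chloride (mixture at the two new centres) | CC(C)[C@H]1CC[C@H](C)C(C(=O)C(OCc2ccccc2)C(Cl)=O)C1=O | intermediate
8 | (5S,8R)-3-(benzyloxy)-4-hydroxy-5-methyl-8-(propan-2-yl)-5,6,7,8-tetrahydro-2H-chromen-2-one | CC(C)[C@H]1CC[C@H](C)c2c(O)c(OCc3ccccc3)c(=O)oc21 | intermediate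
9 | (5S,8R)-3-(benzyloxy)-4-methoxy-5-methyl-8-(propan-2-yl)-5,6,7,8-tetrahydro-2H-chromen-2-one | CC(C)[C@H]1CC[C@H](C)c2c(OC)c(OCc3ccccc3)c(=O)oc21 | intermediate
10 | (5S,8R)-3-hydroxy-4-methoxy-5-methyl-8-(propan-2-yl)-5,6,7,8-tetrahydro-2H-chromen-2-one | CC(C)[C@H]1CC[C@H](C)c2c(OC)c(O)c(=O)oc21 | intermediate
11 | propargyl bromide | C#CCBr | starting material
12 | dichlorodi(propan-2-yl)silane | CC(C)[Si](Cl)(Cl)C(C)C | starting material
13 | allenylmagnesium bromide | C=C=C[Mg]Br | intermediate
14 | chloro[di(propan-2-yl)](prop-2-yn-1-yl)silane | C#CC[Si](Cl)(C(C)C)C(C)C | intermediate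
15 | (5S,8R)-3-{[di(propan-2-yl)(prop-2-yn-1-yl)silyl]oxy}-4-methoxy-5-methyl-8-(propan-2-yl)-5,6,7,8-tetrahydro-2H-chromen-2-one | CC(C)[C@H]1CC[C@H](C)c2c(OC)c(O[Si](CC#C)(C(C)C)C(C)C)c(=O)oc21 | intermediate
16 | 4-methoxy-6-methyl-2H-pyran-2-one | COc1cc(C)oc(=O)c1 | starting material
17 | 3-iodo-4-methoxy-6-methyl-2H-pyran-2-one | COc1cc(C)oc(=O)c1I | intermediate
18 | 4-methoxybenzaldehyde | COc1ccc(C=O)cc1 | starting material
19 | 3-iodo-4-methoxy-6-[(E)-2-(4-methoxyphenyl)ethenyl]-2H-pyran-2-one | COc1cc(/C=C/c2ccc(OC)cc2)oc(=O)c1I | intermediate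
20 | tethered key-step precursor: fused 4-methoxy-2-pyranone, 3-O-silylated by the diisopropyl(propargyl)silyl group whose alkyne carries the styrylpyranone (5S,8R) | CC(C)[C@H]1CC[C@H](C)c2c(OC)c(O[Si](C(C)C)(C(C)C)CC#Cc3c(OC)cc(/C=C/c4ccc(OC)cc4)oc3=O)c(=O)oc21 | intermediate
21 | bridged lactone cycloadduct (2-oxabicyclo[2.2.2]octa-5,7-dien-3-one; pyranone C3 and C6 joined by the former alkyne carbons, both bridgehead configurations) | CC(C)[C@H]1CC[C@H](C)C2=C(OC)C3(C(=O)OC12C(c4c(OC)cc(/C=C/c5ccc(OC)cc5)oc4=O)=C3C6)O[Si]6(C(C)C)C(C)C | intermediate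
22 | oxasilole-fused tetralin (C6–O–Si(iPr)2–CH2–C7 ring, C5 methoxy, C8 pyranone; 1R,4S in tetralin numbering) | CC(C)[C@H]1CC[C@H](C)c2c(OC)c3O[Si](C(C)C)(C(C)C)Cc3c(-c4c(OC)cc(/C=C/c5ccc(OC)cc5)oc4=O)c21 | intermediate
23 | 3-[(5S,8R)-3-hydroxy-2-(hydroxymethyl)-4-methoxy-5-methyl-8-(propan-2-yl)-5,6,7,8-tetrahydronaphthalen-1-yl]-4-methoxy-6-[(E)-2-(4-methoxyphenyl)ethenyl]-2H-pyran-2-one | CC(C)[C@H]1CC[C@H](C)c2c(OC)c(O)c(CO)c(-c3c(OC)cc(/C=C/c4ccc(OC)cc4)oc3=O)c21 | intermediate
24 | (5S,8R)-3-hydroxy-4-methoxy-1-{4-methoxy-6-[(E)-2-(4-methoxyphenyl)ethenyl]-2-oxo-2H-pyran-3-yl}-5-methyl-8-(propan-2-yl)-5,6,7,8-tetrahydronaphthalene-2-carbaldehyde | CC(C)[C@H]1CC[C@H](C)c2c(OC)c(O)c(C=O)c(-c3c(OC)cc(/C=C/c4ccc(OC)cc4)oc3=O)c21 | intermediate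
25 | heimiomycin A | CC(C)[C@H]1CC[C@H](C)c2c(O)c(O)c(C=O)c(-c3c(O)cc(/C=C/c4ccc(O)cc4)oc3=O)c21 | target

**Step count**

Total: 15 steps. Longest linear sequence: 11 steps, from dimethyl 2-(benzyloxy)malonate 4 (steps 2, 3, 4, 5, 6, 8, 11, 12, 13, 14, 15).

**Steps most likely to fail**

Step 12 (tethered cycloaddition). The alkyne may fail to reach the fully substituted C3 and C6 termini, because the five-membered oxasilole must form on a bicyclic transition state and the pyranone-bearing alkyne carbon is crowded by the isopropyl-bearing C1. Thermal Si–O cleavage, intermolecular cycloaddition onto the second pyranone, or attack of the neighbouring methoxy oxygen on the alkyne could then take over. The fallback uses the known intermolecular Diels–Alder reaction of a 3-silyloxy-2-pyranone with an electron-poor alkyne. It sets out from 19 and 10 and returns at 24. Sonogashira coupling of 19 with prop-2-yn-1-ol (PdCl2(PPh3)2, CuI, Et3N) would give the propargylic alcohol F1, and MnO2 would oxidise it to the ynal F2. Separately, 10 would be silylated with TBSCl and imidazole to the tert-butyldimethylsilyl ether F3. Heating F2 with F3 (PhMe, 160–180 °C, or under high pressure) should give, after loss of CO2, the silyl-protected salicylaldehyde F4. The formyl-bearing alkyne carbon is expected beside the silyloxy terminus from the polarisation of the ynal and of the 1-oxygenated diene, and a regioisomer would be separated if it forms. HF·pyridine in THF would then remove the silyl group to give 24, so that steps 13 and 14 are not needed.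

Step 4 (pyranone annulation). O-Acylation or protodesilylation of the enol ether by the HCl set free, ketene formation from the α-alkoxy acid chloride, or epimerisation of the isopropyl-bearing centre in 7 before ring closure could spoil the annulation. The fallback brings in the C3 oxygen after the ring is made. It sets out from 3 and returns at 8. Reaction of 3 with malonyl dichloride (Et2O, −78 °C → rt) would give the 3-unsubstituted 4-hydroxypyranone F5. Diazo transfer (4-acetamidobenzenesulfonyl azide, Et3N, MeCN) would give the 3-diazo-2,4-dione F6. O–H insertion into benzyl alcohol catalysed by Rh2(OAc)4, followed by enolisation, would give 8.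

Step 11 (Sonogashira coupling). The silyl ether could be cleaved by the amine hydroiodide, the alkyne could dimerise oxidatively (Glaser coupling), or Pd/Cu could promote 5-endo attack of the neighbouring methoxy oxygen on the new alkyne followed by iodide demethylation to a furopyranone. The fallback couples without amine, copper or nucleophilic iodide. It sets out from 15 and returns at 20. The alkyne terminus of 15 would be stannylated with Bu3SnNEt2 (PhMe, 60 °C) to the alkynylstannane F7, and Stille coupling of F7 with 19 (Pd(PPh3)4, PhMe, 60 °C) would give 20.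

**Further compounds**

F1 | step 12 | 3-(3-hydroxyprop-1-yn-1-yl)-4-methoxy-6-[(E)-2-(4-methoxyphenyl)ethenyl]-2H-pyran-2-one | COc1cc(/C=C/c2ccc(OC)cc2)oc(=O)c1C#CCO
F2 | step 12 | 3-{4-methoxy-6-[(E)-2-(4-methoxyphenyl)ethenyl]-2-oxo-2H-pyran-3-yl}prop-2-ynal | COc1cc(/C=C/c2ccc(OC)cc2)oc(=O)c1C#CC=O
F3 | step 12 | (5S,8R)-3-[(tert-butyldimethylsilyl)oxy]-4-methoxy-5-methyl-8-(propan-2-yl)-5,6,7,8-tetrahydro-2H-chromen-2-one | CC(C)[C@H]1CC[C@H](C)c2c(OC)c(O[Si](C)(C)C(C)(C)C)c(=O)oc21
F4 | step 12 | 3-O-(tert-butyldimethylsilyl) ether of aldehyde 24 | CC(C)[C@H]1CC[C@H](C)c2c(OC)c(O[Si](C)(C)C(C)(C)C)c(C=O)c(-c3c(OC)cc(/C=C/c4ccc(OC)cc4)oc3=O)c21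
F5 | step 4 | (5S,8R)-4-hydroxy-5-methyl-8-(propan-2-yl)-5,6,7,8-tetrahydro-2H-chromen-2-one | CC(C)[C@H]1CC[C@H](C)c2c(O)cc(=O)oc21
F6 | step 4 | (5S,8R)-3-diazo-5-methyl-8-(propan-2-yl)-5,6,7,8-tetrahydro-2H-chromene-2,4(3H)-dione | CC(C)[C@H]1CC[C@H](C)C2=C1OC(=O)C(=[N+]=[N-])C2=O
F7 | step 11 | (5S,8R)-3-{[di(propan-2-yl)(3-(tributylstannyl)prop-2-yn-1-yl)silyl]oxy}-4-methoxy-5-methyl-8-(propan-2-yl)-5,6,7,8-tetrahydro-2H-chromen-2-one | CC(C)[C@H]1CC[C@H](C)c2c(OC)c(O[Si](CC#C[Sn](CCCC)(CCCC)CCCC)(C(C)C)C(C)C)c(=O)oc21
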